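**Plan**

- Retrosynthesis: the acetate and then the butanoate are removed from the two benzylic CH2O groups. The bond between one benzylic CH2 of the five-membered ring and the ring-fusion carbon next to the only aromatic C–H is then cut by a retro-1,2-shift. The indane becomes a 3,3-dimethylcyclobutane spiro-fused to a 1-(hydroxymethyl)cyclohexadienyl cation, which traces back to the spiro-oxirane of a cross-conjugated dienone.
- Enabling feature: the bridge ArC–CH2–CMe2–CH2–ArC is symmetric, so a symmetric spirocyclobutane can stand in for it. One of the two carbons flanking the spiro centre is the only unsubstituted carbon of the six-membered ring, so it can receive the migrating CH2 and then lose H+ to complete the benzene ring.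
- Forward, ring order: the purchased cyclobutane comes first. The six-membered ring is built by Michael–Claisen annulation (spiro[3.5]nonane-5,7-dione). A temporary spiro-cyclopropane at C6 is opened by HCl to the 2-chloroethyl chain.
- A Stork–Danheiser addition brings the future acetoxymethyl carbon, DDQ gives the dienone, and a sulfonium ylide adds the last carbon as an oxirane.
- In the key step the cyclobutane expands to the cyclopentane while the six-membered ring aromatises. Only the benzylic OH destined for the butanoate is set free there, so the two esters are differentiated without selective acylation (MOM → OH → OAc at the end).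
- Stereochemistry: the target has no stereocentre. Compounds 6, 8 and 11 are racemic and their stereocentres vanish later.

Key step: step 8

Remark: tributyl[(methoxymethoxy)methyl]stannane is taken as a purchasable reagent; SMILES of racemic intermediates carry no descriptors.

**Route**

Step 1
Reactants: 1 3,3-dimethylcyclobutane-1-carboxylic acid
Product: 2 1-(3,3-dimethylcyclobutyl)ethan-1-one
Conditions: MeLi (2.2 equiv), Et2O, 0 °C → rt; aq. NH4Cl
Reagents that add atoms: methyllithium [Li]C
Why: The second equivalent of methyllithium adds to the lithium carboxylate to give a stable gem-dialkoxide that releases the methyl ketone only on aqueous work-up (methyl ketone synthesis from a carboxylic acid), so no tertiary alcohol should form.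

Step 2
Reactants: 2 1-(3,3-dimethylcyclobutyl)ethan-1-one; 3 methyl acrylate
Product: 4 2,2-dimethylspiro[3.5]nonane-5,7-dione
Conditions: KOt-Bu, THF, 0 °C → rt; then aq. HCl
Reagents that add atoms: none
Why: Under equilibrating conditions the ketone should add to the acrylate through its more substituted (cyclobutyl) α-carbon and the methyl-derived enolate then closes onto the ester (Michael–Claisen annulation, as in the preparation of 4,4-dimethylcyclohexane-1,3-dione from isopropyl methyl ketone), the 1,3-dione enolate being a thermodynamic sink that only this regioisomer can reach.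

Step 3
Reactants: 4 2,2-dimethylspiro[3.5]nonane-5,7-dione
Product: 5 7,7-dimethyldispiro[2.1.3^5.3^3]undecane-4,11-dione
Conditions: BrCH2CH2Br, K2CO3, DMSO, rt
Reagents that add atoms: 1,2-dibromoethane BrCCBr
Why: Double C-alkylation of the doubly activated C6 methylene by the 1,2-dihalide, the second bond closing 3-exo-tet, is the standard spirocyclopropanation of cyclohexane-1,3-diones.

Step 4
Reactants: 5 7,7-dimethyldispiro[2.1.3^5.3^3]undecane-4,11-dione
Product: 7 6-(2-chloroethyl)-7-methoxy-2,2-dimethylspiro[3.5]non-6-en-5-one, via chloroethyl dione 6 (not isolated)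
Conditions: HCl (4 M in dioxane), 0 °C → rt, evaporate; then HC(OMe)3, MeOH, TsOH (cat.), rt
Reagents that add atoms: hydrogen chloride Cl; trimethyl orthoformate COC(OC)OC (source of the methoxy group)
Why: The doubly acceptor-activated cyclopropane should undergo homo-conjugate addition of HCl to give the 2-(2-chloroethyl)-1,3-dione, whose less hindered carbonyl (C7, remote from the spiro centre) is then converted into the methyl enol ether under acid catalysis at room temperature (vinylogous ester formation), leaving the C5 carbonyl next to the spiro carbon free.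

Step 5
Reactants: 7 6-(2-chloroethyl)-7-methoxy-2,2-dimethylspiro[3.5]non-6-en-5-one
Product: 9 6-(2-chloroethyl)-5-[(methoxymethoxy)methyl]-2,2-dimethylspiro[3.5]non-5-en-7-one, via tertiary carbinol 8 (not isolated)
Conditions: Bu3SnCH2OMOM, n-BuLi, THF, −78 °C; then 7, −78 → −30 °C; then 1 M HCl, THF, 0 °C → rt
Reagents that add atoms: tributyl[(methoxymethoxy)methyl]stannane CCCC[Sn](CCCC)(CCCC)COCOC
Why: Tin–lithium exchange gives the α-alkoxymethyllithium, which should add 1,2 to the non-enolisable C5 carbonyl, and mild aqueous acid then hydrolyses the enol ether and eliminates the tertiary hydroxyl with transposition of the carbonyl (Stork–Danheiser sequence) while the MOM acetal and the primary chloride survive.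

Step 6
Reactants: 9 6-(2-chloroethyl)-5-[(methoxymethoxy)methyl]-2,2-dimethylspiro[3.5]non-5-en-7-one
Product: 10 6-(2-chloroethyl)-5-[(methoxymethoxy)methyl]-2,2-dimethylspiro[3.5]nona-5,8-dien-7-one
Conditions: DDQ, 1,4-dioxane, reflux
Reagents that add atoms: none
Why: DDQ should dehydrogenate the α′,β′-positions (C8–C9) of this 4,4-disubstituted cyclohexenone through its cross-conjugated dienol, as in the Δ1-dehydrogenation of steroidal 4-en-3-ones, to give the cross-conjugated dienone.

Step 7
Reactants: 10 6-(2-chloroethyl)-5-[(methoxymethoxy)methyl]-2,2-dimethylspiro[3.5]nona-5,8-dien-7-one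
Product: 11 2'-(2-chloroethyl)-3'-[(methoxymethoxy)methyl]-3'',3''-dimethyldispiro[oxirane-2,1'-cyclohexane-4',1''-cyclobutane]-2',5'-diene (racemic)
Conditions: Me3S+ I−, n-BuLi, THF, −10 → 0 °C
Reagents that add atoms: trimethylsulfonium iodide C[S+](C)C.[I-]
Why: Dimethylsulfonium methylide adds irreversibly 1,2 to the dienone carbonyl and the betaine closes to the oxirane (Corey–Chaykovsky epoxidation) at a temperature where the primary chloride should not be alkylated.

Step 8
Reactants: 11 2'-(2-chloroethyl)-3'-[(methoxymethoxy)methyl]-3'',3''-dimethyldispiro[oxirane-2,1'-cyclohexane-4',1''-cyclobutane]-2',5'-diene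
Product: 12 [6-(2-chloroethyl)-7-[(methoxymethoxy)methyl]-2,2-dimethyl-2,3-dihydro-1H-inden-5-yl]methanol
Conditions: CSA (10 mol %), CH2Cl2, 0 °C → rt
Reagents that add atoms: none
Why: Acid opens the oxirane at its tertiary, doubly allylic C–O bond to give a 1-(hydroxymethyl)cyclohexadienyl cation whose charge sits on the carbinyl carbon and on the two ring carbons flanking the spiro centre; one of the two equivalent cyclobutane C–C bonds then shifts (suprafacial 1,2-alkyl shift) from the spiro carbon to the unsubstituted flanking carbon, and loss of that carbon's proton completes the benzene ring. The closest known reaction type is the dienol–benzene (dienone–phenol) rearrangement of 4,4-spiro-annulated cyclohexadienyl cations, entered here from a Corey–Chaykovsky oxirane and combined with the cyclobutylcarbinyl-to-cyclopentyl cation ring expansion. The cyclopentane is not closed by a cyclisation: it arises by one-carbon ring expansion of the cyclobutane through the 1,2-shift, which makes the new aryl–CH2 bond, and the benzene ring arises from the existing six-membered ring by deprotonation (aromatisation). No stereocentre is formed, and the one at the oxirane carbon of 11 is destroyed. The step needs the shift to go to the C–H terminus and not to the terminus bearing CH2OMOM, and to outrun a 1,2-hydride shift from the CH2O group: the first should be secured because the alkoxymethyl group is hardly a better donor than H, a shift to it would create a quaternary carbon between two substituted neighbours and only the C–H terminus can lose a proton to aromatise, the second by the release of about 20 kcal/mol of ring strain and because any aldehyde formed can return to the same cation through its dienol under the acidic conditions. Because the CH2–CMe2–CH2 bridge is symmetric, either cyclobutane bond gives the same indane.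

Step 9
Reactants: 12 [6-(2-chloroethyl)-7-[(methoxymethoxy)methyl]-2,2-dimethyl-2,3-dihydro-1H-inden-5-yl]methanol
Product: 13 [6-(2-chloroethyl)-7-[(methoxymethoxy)methyl]-2,2-dimethyl-2,3-dihydro-1H-inden-5-yl]methyl butanoate
Conditions: (PrCO)2O, Et3N, DMAP (cat.), CH2Cl2, 0 °C → rt
Reagents that add atoms: butanoic anhydride CCCC(=O)OC(=O)CCC
Why: DMAP-catalysed acylation of the only free hydroxyl, a primary benzylic alcohol, with the anhydride is routine and places the butanoate unambiguously.

Step 10
Reactants: 13 [6-(2-chloroethyl)-7-[(methoxymethoxy)methyl]-2,2-dimethyl-2,3-dihydro-1H-inden-5-yl]methyl butanoate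
Product: 14 [6-(2-chloroethyl)-7-(hydroxymethyl)-2,2-dimethyl-2,3-dihydro-1H-inden-5-yl]methyl butanoate
Conditions: ZnBr2, n-PrSH, CH2Cl2, 0 °C
Reagents that add atoms: none
Why: Zinc bromide activates the acetal and the thiol captures the methoxymethyl unit, which should cleave the MOM ether within minutes at 0 °C without touching the butanoate or the alkyl chloride (Lewis acid/thiol MOM cleavage).

Step 11
Reactants: 14 [6-(2-chloroethyl)-7-(hydroxymethyl)-2,2-dimethyl-2,3-dihydro-1H-inden-5-yl]methyl butanoate
Product: 15 [7-(acetyloxymethyl)-6-(2-chloroethyl)-2,2-dimethyl-2,3-dihydro-1H-inden-5-yl]methyl butanoate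
Conditions: Ac2O, pyridine, DMAP (cat.), CH2Cl2, rt
Reagents that add atoms: acetic anhydride CC(=O)OC(C)=O
Why: Standard DMAP-catalysed acetylation of the liberated primary benzylic alcohol should give the target, the two ester groups being too far apart (meta) for acyl transfer.

**Compound list**

1 | 3,3-dimethylcyclobutane-1-carboxylic acid | CC1(C)CC(C1)C(O)=O | starting material
2 | 1-(3,3-dimethylcyclobutyl)ethan-1-one | CC(=O)C1CC(C)(C)C1 | intermediate
3 | methyl acrylate (methyl prop-2-enoate) | C=CC(=O)OC | starting material
4 | 2,2-dimethylspiro[3.5]nonane-5,7-dione (cyclobutane spiro at the carbon next to one carbonyl of a cyclohexane-1,3-dione) | O=C1CC(=O)CCC12CC(C)(C)C2 | intermediate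
5 | 7,7-dimethyldispiro[2.1.3^5.3^3]undecane-4,11-dione (compound 4 with a spiro-cyclopropane on the carbon between the two carbonyls) | O=C1C2(CC2)C(=O)CCC13CC(C)(C)C3 | intermediate
6 | 6-(2-chloroethyl)-2,2-dimethylspiro[3.5]nonane-5,7-dione (racemic, largely enolised) | O=C1C(CCCl)C(=O)CCC12CC(C)(C)C2 | intermediate
7 | 6-(2-chloroethyl)-7-methoxy-2,2-dimethylspiro[3.5]non-6-en-5-one | O=C1C(CCCl)=C(OC)CCC12CC(C)(C)C2 | intermediate
8 | 6-(2-chloroethyl)-7-methoxy-5-[(methoxymethoxy)methyl]-2,2-dimethylspiro[3.5]non-6-en-5-ol (racemic) | OC1(COCOC)C(CCCl)=C(OC)CCC12CC(C)(C)C2 | intermediate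
9 | 6-(2-chloroethyl)-5-[(methoxymethoxy)methyl]-2,2-dimethylspiro[3.5]non-5-en-7-one | O=C1CCC2(CC(C)(C)C2)C(COCOC)=C1CCCl | intermediate
10 | 6-(2-chloroethyl)-5-[(methoxymethoxy)methyl]-2,2-dimethylspiro[3.5]nona-5,8-dien-7-one | O=C1C=CC2(CC(C)(C)C2)C(COCOC)=C1CCCl | intermediate
11 | 2'-(2-chloroethyl)-3'-[(methoxymethoxy)methyl]-3'',3''-dimethyldispiro[oxirane-2,1'-cyclohexane-4',1''-cyclobutane]-2',5'-diene (racemic; spiro-oxirane on the former carbonyl carbon of 10) | C1OC12C=CC3(CC(C)(C)C3)C(COCOC)=C2CCCl | intermediate
12 | [6-(2-chloroethyl)-7-[(methoxymethoxy)methyl]-2,2-dimethyl-2,3-dihydro-1H-inden-5-yl]methanol | OCc1cc2c(c(COCOC)c1CCCl)CC(C)(C)C2 | intermediate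
13 | [6-(2-chloroethyl)-7-[(methoxymethoxy)methyl]-2,2-dimethyl-2,3-dihydro-1H-inden-5-yl]methyl butanoate | CCCC(=O)OCc1cc2c(c(COCOC)c1CCCl)CC(C)(C)C2 | intermediate
14 | [6-(2-chloroethyl)-7-(hydroxymethyl)-2,2-dimethyl-2,3-dihydro-1H-inden-5-yl]methyl butanoate | CCCC(=O)OCc1cc2c(c(CO)c1CCCl)CC(C)(C)C2 | intermediate
15 | [7-(acetyloxymethyl)-6-(2-chloroethyl)-2,2-dimethyl-2,3-dihydro-1H-inden-5-yl]methyl butanoate | CCCC(=O)OCc1cc2c(c(COC(C)=O)c1CCCl)CC(C)(C)C2 | target

**Step count and risks**

Total steps: 11. Longest linear sequence: 11 (from 1).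

Steps most likely to fail:

Step 8. The hydroxymethyl-substituted dienyl cation may collapse by a 1,2-hydride shift from the oxygen-bearing CH2 (oxirane-to-aldehyde isomerisation), or the acetal may be attacked by the acid, before the ring-expanding shift takes place. The fallback sets out from 10 and comes back at 12. Vinylmagnesium bromide with CeCl3 should add 1,2 to the dienone carbonyl to give 6-(2-chloroethyl)-7-ethenyl-5-[(methoxymethoxy)methyl]-2,2-dimethylspiro[3.5]nona-5,8-dien-7-ol F1. Catalytic acid then ionises this tertiary carbinol to a cation that carries no β-oxygen, so that only the ring-expanding shift and aromatisation remain, giving 5-(2-chloroethyl)-6-ethenyl-4-[(methoxymethoxy)methyl]-2,2-dimethyl-2,3-dihydro-1H-indene F2. Ozonolysis of the vinyl group with NaBH4 work-up converts it into the hydroxymethyl group of 12.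

Step 5. The 1,2-addition may be blocked by the flanking spiro ring and chloroethyl chain, so that the organolithium instead removes a γ-proton at C8 or attacks the alkyl chloride. The fallback sets out from 7 and comes back at 9. The slimmer and less basic vinylcerium reagent (vinylmagnesium bromide, CeCl3) is added and the adduct hydrolysed with dilute acid to 6-(2-chloroethyl)-5-ethenyl-2,2-dimethylspiro[3.5]non-5-en-7-one F3. The terminal alkene is cleaved selectively (OsO4 cat., NaIO4, 2,6-lutidine) to 6-(2-chloroethyl)-2,2-dimethyl-7-oxospiro[3.5]non-5-ene-5-carbaldehyde F4. The aldehyde alone is reduced with NaBH(OAc)3 to 6-(2-chloroethyl)-5-(hydroxymethyl)-2,2-dimethylspiro[3.5]non-5-en-7-one F5, and MOMCl with i-Pr2NEt gives 9.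

Step 2. The Michael addition may go through the methyl group instead of the cyclobutyl methine (exocyclic enolisation of a cyclobutane is strained), or the acrylate may polymerise. The fallback sets out from 1 and comes back at 4. Fischer esterification gives methyl 3,3-dimethylcyclobutane-1-carboxylate F6. Its LDA enolate is alkylated with 2-(2-bromoethyl)-2-methyl-1,3-dioxolane to methyl 3,3-dimethyl-1-[2-(2-methyl-1,3-dioxolan-2-yl)ethyl]cyclobutane-1-carboxylate F7, which sets the quaternary carbon without regiochemical ambiguity. Aqueous acid unmasks methyl 3,3-dimethyl-1-(3-oxobutyl)cyclobutane-1-carboxylate F8, and KOt-Bu closes the 1,3-dione 4 by intramolecular Claisen condensation.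

**Further compounds**

F1 | step 8 | 6-(2-chloroethyl)-7-ethenyl-5-[(methoxymethoxy)methyl]-2,2-dimethylspiro[3.5]nona-5,8-dien-7-ol | OC1(C=C)C=CC2(CC(C)(C)C2)C(COCOC)=C1CCCl
F2 | step 8 | 5-(2-chloroethyl)-6-ethenyl-4-[(methoxymethoxy)methyl]-2,2-dimethyl-2,3-dihydro-1H-indene | C=Cc1cc2c(c(COCOC)c1CCCl)CC(C)(C)C2
F3 | step 5 | 6-(2-chloroethyl)-5-ethenyl-2,2-dimethylspiro[3.5]non-5-en-7-one | O=C1CCC2(CC(C)(C)C2)C(C=C)=C1CCCl
F4 | step 5 | 6-(2-chloroethyl)-2,2-dimethyl-7-oxospiro[3.5]non-5-ene-5-carbaldehyde | O=CC1=C(CCCl)C(=O)CCC12CC(C)(C)C2
F5 | step 5 | 6-(2-chloroethyl)-5-(hydroxymethyl)-2,2-dimethylspiro[3.5]non-5-en-7-one | O=C1CCC2(CC(C)(C)C2)C(CO)=C1CCCl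
F6 | step 2 | methyl 3,3-dimethylcyclobutane-1-carboxylate | COC(=O)C1CC(C)(C)C1
F7 | step 2 | methyl 3,3-dimethyl-1-[2-(2-methyl-1,3-dioxolan-2-yl)ethyl]cyclobutane-1-carboxylate | COC(=O)C1(CCC2(C)OCCO2)CC(C)(C)C1
F8 | step 2 | methyl 3,3-dimethyl-1-(3-oxobutyl)cyclobutane-1-carboxylate | COC(=O)C1(CCC(C)=O)CC(C)(C)C1
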